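The catalyst cannot be kept away from either hand of the substrate, so the flasks below make both products, and the question is in what proportion.

| setting | theta | epsilon | gamma |
|---|---|---|---|
| left-handed substrate | 0.10 M | 0.10 M | 0.10 M |
| partner | 0.300 M | 0.300 M | 0.300 M |
| free catalyst | 3.4 mM | 3.4 mM | 3.4 mM |
| impurity | 3.9 mM | 3.9 mM | 3.9 mM |
| added ligand | 3.7 mM | 3.7 mM | 3.7 mM |
| right-handed substrate | 0.10 M | 0.10 M | 0.10 M |
| temperature | 0 °C | 30 °C | −30 °C |
| time | 40 h | 40 h | 40 h |

    partner + free catalyst + right-handed substrate → free catalyst + right-handed product (k1 = 79 L² mol⁻² h⁻¹, Ea1 = 48.0 kJ mol⁻¹)
    left-handed substrate ⇌ right-handed substrate (k2 = 0.042 h⁻¹, Ea2 = 89.0 kJ mol⁻¹)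
    free catalyst + impurity → spent catalyst (k3 = 1800 L mol⁻¹ h⁻¹, Ea3 = 42.0 kJ mol⁻¹)
    partner + free catalyst + left-handed substrate → free catalyst + left-handed product (k4 = 920 L² mol⁻² h⁻¹, Ea4 = 45.0 kJ mol⁻¹)
    partner → decomposed reagent (k5 = 0.26 h⁻¹, Ea5 = 87.0 kJ mol⁻¹)
    free catalyst + added ligand ⇌ idle complex, settled at all times (K6 = 110 L mol⁻¹, ΔH6 = −79.0 kJ mol⁻¹)
    (constants at 0 °C)

- free catalyst is single-handed; left-handed substrate and right-handed substrate are mirror images of each other, charged as a racemate, each of them at the stated concentration
- the list of constants is for 0 °C, to be carried to other temperatures by the activation energies and enthalpies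
- an excess is the difference of the two amounts in percent of their sum
- an excess is below zero if the other one leads

- the flask that comes out highest in excess of left-handed product over right-handed product, or "all alike" when all lie within 1.5 percentage points (theta / epsilon / gamma / all alike)
- excess of left-handed product over right-handed product at the end, theta
- excess of left-handed product over right-handed product at the end, epsilon
- excess of left-handed product over right-handed product at the end, gamma

By my reckoning two rates matter: that of the left-handed product and that of the right-handed product. Both carry c(partner) and c(free catalyst) as the same factors, so their quotient contains neither. It is 920 L² mol⁻² h⁻¹ over 79 L² mol⁻² h⁻¹, times c(left-handed substrate)/c(right-handed substrate). Partner decay and catalyst death therefore slow both rates together. The constant part of the quotient is the selectivity factor s, the ratio of the two rate constants at equal substrate, 11.6 at 0 °C.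

Now the two ends. With racemisation fast, the substrates stay equal and the excess is s less one over s plus one, which is also the excess of the first product formed. With no racemisation, the left-handed substrate falls faster, the logarithm of the remaining right-handed fraction being that of the left-handed fraction divided by s, and the excess sinks below that ceiling.

Theta lies near this second end, since the substrates' relaxation half-life of 8.25 h exceeds the partner's half-life by decay of 2.67 h. Theta's impurity, 3.9 mM, also exceeds its catalyst, 3.4 mM, and each impurity kills one catalyst. The time integral of c(free catalyst) thus reaches at most ln(c(impurity) charged / c(impurity) left) over the rate constant 1800 L mol⁻¹ h⁻¹. With partner held at its charge and no racemisation, the logarithm of the remaining left-handed fraction falls by at most 0.315. That puts theta's excess between 82.0% and the ceiling of 84.2%.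

Temperature moves s through the activation energies, which differ by 3.00 kJ mol⁻¹. Epsilon has s = 10.2 and a ceiling of 82.2%. Gamma has s = 13.7 and a ceiling of 86.4%. My pick is gamma.

The forecast names gamma, with 81% for theta (79.5% to 82.5%), 80.5% for epsilon (78.5% to 82%) and 85.8% for gamma (84.5% to 86.4%), holding that “the excess is essentially a kinetic resolution”. For theta its central number stands a little below my bracket.

The simulation gives gamma on top, with 82.6% in theta, 81.1% in epsilon and 85.8% in gamma.

The neighbouring flask is theta with 1.2 M of partner, and it ends with 31.9% left-handed product. Drawn from the left-handed share of the charge with no refill, that amount and s = 11.6 give 4.18% right-handed product, against 4.05% in the flask. The reckoned excess is 76.8%, and that flask ends at 77.5%.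

Its constants were drawn at random within sensible limits; the flask was simulated.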